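## Retrosynthetic overview

1. The last step is hydrogenolysis of six benzyl ethers; before it, an allyl ester on C3 of ring C of the dihydroflavonol unit is removed by Pd-catalysed decarboxylation.
2. Key disconnection: C3–C4 of ring C of the dihydroflavonol unit. It is closed by a chiral-carbene-catalysed intramolecular crossed benzoin of the ring A aldehyde (C4) onto the ketone (C3) of a racemic β-aryloxy α-keto ester, with dynamic kinetic resolution at C2.
3. Enabling feature: the α-ketol C4(=O)–C3(OH) of ring C, with its ketone on ring A, is a benzoin retron. C2 (benzylic, bound to O1, next to C3) epimerises through the enol as long as C3 is a ketone carbon.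
4. Further disconnections: O1–C2 (phenol plus α-bromo keto ester), biaryl C8–C3' (Suzuki–Miyaura), flavone pyranone (chalcone, oxidative cyclisation).
5. Ring order: the pyranone of the flavone unit first, ring C of the dihydroflavonol unit last; all other rings come from the starting materials.

Key step: step 10

Remark 1: compound 16 is drawn as the keto tautomer; it is expected to exist mainly as the achiral enol, so C2 is only fixed in step 10.
Remark 2: the sense of induction in step 10 is assigned by analogy; if the (5aS,10bR) triazolium salt favours 2S, its commercially available antipode is used instead.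

## Route

Step 1
Reactants: 1 1-[2,4-bis(benzyloxy)-6-hydroxyphenyl]ethan-1-one; 2 4-(benzyloxy)-3-bromobenzaldehyde
Product: 3 (E)-1-[2,4-bis(benzyloxy)-6-hydroxyphenyl]-3-[4-(benzyloxy)-3-bromophenyl]prop-2-en-1-one
Conditions: KOH (aq.), EtOH/THF, rt
Reagents that add atoms: none
Why: Claisen–Schmidt condensation, in which the acetophenone enolate adds to the non-enolisable aldehyde and the aldol dehydrates to the (E)-chalcone while the chelated 2'-hydroxyl stays free.

Step 2
Reactants: 3 the chalcone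
Product: 4 5,7-bis(benzyloxy)-2-[4-(benzyloxy)-3-bromophenyl]-4H-chromen-4-one
Conditions: I2 (10 mol%), DMSO, 120 °C
Reagents that add atoms: none
Why: Iodine-catalysed oxidative cyclisation of a 2'-hydroxychalcone with DMSO as terminal oxidant is a standard flavone synthesis and should leave the aryl bromide and the benzyl ethers untouched.

Step 3
Reactants: 4 the 3'-bromoflavone
Product: 5 5,7-bis(benzyloxy)-2-[4-(benzyloxy)-3-(4,4,5,5-tetramethyl-1,3,2-dioxaborolan-2-yl)phenyl]-4H-chromen-4-one
Conditions: bis(pinacolato)diboron, PdCl2(dppf) (5 mol%), KOAc, 1,4-dioxane, 90 °C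
Reagents that add atoms: bis(pinacolato)diboron, CC1(C)OB(OC1(C)C)B1OC(C)(C)C(C)(C)O1
Why: Miyaura borylation of an aryl bromide by zerovalent palladium formed in situ, with KOAc too weak a base to open the flavone ring or to drive homocoupling.

Step 4
Reactants: 6 3,5-bis(benzyloxy)phenol
Product: 8 2,4-bis(benzyloxy)-6-hydroxybenzaldehyde, via hydroxymethylphenol 7 (not isolated)
Conditions: MgCl2, Et3N, paraformaldehyde, MeCN, reflux
Reagents that add atoms: paraformaldehyde (as formaldehyde), C=O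
Why: Magnesium-mediated ortho-formylation (Casnati–Skattebøl), in which the magnesium phenoxide directs hydroxymethylation to the carbon next to the hydroxyl and a second formaldehyde oxidises the benzylic alkoxide by hydride transfer, so that no para aldehyde is expected.

Step 5
Reactants: 8 2,4-bis(benzyloxy)-6-hydroxybenzaldehyde
Product: 9 4,6-bis(benzyloxy)-2-hydroxy-3-iodobenzaldehyde
Conditions: N-iodosuccinimide (1.0 equiv), DMF, 0 °C to rt
Reagents that add atoms: N-iodosuccinimide, O=C1CCC(=O)N1I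
Why: Electrophilic aromatic iodination, expected at C3 next to the chelated hydroxyl by analogy with the iodination of 2-hydroxy-4,6-dialkoxyaryl ketones that is used to reach 8-iodoflavones.

Step 6
Reactants: 9 4,6-bis(benzyloxy)-2-hydroxy-3-iodobenzaldehyde; 5 the flavone 3'-boronate
Product: 10 4,6-bis(benzyloxy)-3-{2-(benzyloxy)-5-[5,7-bis(benzyloxy)-4-oxo-4H-chromen-2-yl]phenyl}-2-hydroxybenzaldehyde
Conditions: Pd(OAc)2 (5 mol%), SPhos (2-dicyclohexylphosphino-2',6'-dimethoxybiphenyl, 10 mol%), K3PO4, toluene/H2O, 80 °C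
Reagents that add atoms: none
Why: Suzuki–Miyaura coupling, in which the bulky electron-rich biaryl phosphine should support oxidative addition to the electron-rich iodide and transmetalation to a tri-ortho-substituted biaryl, as in couplings of 8-iodoflavones with flavone 3'-boronates.

Step 7
Reactants: 11 1-(benzyloxy)-4-(chloromethyl)benzene; 12 diallyl oxalate
Product: 14 allyl 3-[4-(benzyloxy)phenyl]-2-oxopropanoate, via Grignard reagent 13 (not isolated)
Conditions: Mg, Et2O/THF, rt; then 12 (2 equiv), THF, −78 °C; 1 M HCl quench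
Reagents that add atoms: none
Why: Acylation of a benzylic Grignard reagent by a dialkyl oxalate at low temperature, which stops at the α-keto ester because the tetrahedral magnesium hemiketal persists until the quench.

Step 8
Reactants: 14 allyl 3-[4-(benzyloxy)phenyl]-2-oxopropanoate
Product: 15 allyl 3-[4-(benzyloxy)phenyl]-3-bromo-2-oxopropanoate (racemic)
Conditions: N-bromosuccinimide (1.0 equiv), CH2Cl2, 0 °C
Reagents that add atoms: N-bromosuccinimide, O=C1CCC(=O)N1Br
Why: α-Bromination of a ketone through its enol, since the arylpyruvate is largely enolised and the enol should react with NBS at the benzylic carbon much faster than the allyl group or the arene.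

Step 9
Reactants: 10 the biaryl salicylaldehyde; 15 the bromo keto ester
Product: 16 allyl 3-[4-(benzyloxy)phenyl]-3-(3,5-bis(benzyloxy)-6-{2-(benzyloxy)-5-[5,7-bis(benzyloxy)-4-oxo-4H-chromen-2-yl]phenyl}-2-formylphenoxy)-2-oxopropanoate (racemic)
Conditions: K2CO3, acetone, 0 °C to rt
Reagents that add atoms: none
Why: Williamson-type SN2 O-alkylation of the phenoxide by a secondary bromide activated by the adjacent carbonyl group; the new C–O stereocentre is deliberately formed as a racemate because it is labile.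

Step 10
Reactants: 16 the racemic aldehyde keto ester
Product: 17 allyl (2R,3S)-5,7-bis(benzyloxy)-8-{2-(benzyloxy)-5-[5,7-bis(benzyloxy)-4-oxo-4H-chromen-2-yl]phenyl}-2-[4-(benzyloxy)phenyl]-3-hydroxy-4-oxochromane-3-carboxylate (2-aryl trans to the ester)
Conditions: (5aS,10bR)-2-(pentafluorophenyl)-5a,10b-dihydro-4H,6H-indeno[2,1-b][1,2,4]triazolo[4,3-d][1,4]oxazin-2-ium tetrafluoroborate (20 mol%), iPr2NEt (1 equiv), toluene, 4 Å molecular sieves, argon, rt to 40 °C
Reagents that add atoms: none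
Why: Proposed new method: the triazolylidene adds to the only aldehyde of 16 (C4) to give the Breslow intermediate, whose nucleophilic C4 adds to the ketone carbonyl C3 of the keto tautomer, and proton transfer with loss of the carbene leaves the C4 ketone and the C3 tertiary carbinol. The closest known reaction types are the carbene-catalysed intramolecular crossed aldehyde–ketone benzoin that gives 3-hydroxychroman-4-ones and the carbene-catalysed dynamic kinetic cross-benzoin of β-stereogenic α-keto esters; their combination in one ring closure on a β-aryloxy-β-aryl keto ester is not known. Ring C closes in a 6-exo-trig mode, C4 attacking the exocyclic C3=O. C3 is set by the chiral carbene, which selects the ketone face in a hydrogen-bonded chair-like transition state, and C2 is set by dynamic kinetic resolution: the two C2 epimers of 16 interconvert through the enol, and the one that places the 4-(benzyloxy)phenyl group equatorial and anti to the ester should cyclise faster, so C2 follows C3. The step needs chemoselectivity, secured because the ketone cannot form an acyl anion equivalent and the keto ester carbonyl is the best electrophile, and it needs epimerisation faster than closure, secured by the acidity of the C2–H between aryl, aryloxy and 1,2-dicarbonyl groups. After closure C2 is no longer next to a carbonyl group and is locked.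

Step 11
Reactants: 17 the allyl ester
Product: 19 (2R,3R)-hexa-O-benzyl dihydroflavonol–flavone, via keto acid 18 (not isolated)
Conditions: Pd(OAc)2 (5 mol%), PPh3 (20 mol%), HCO2H, Et3N, THF, rt
Reagents that add atoms: none
Why: Palladium-catalysed decarboxylation–hydrogenolysis of an allyl β-keto ester (Tsuji–Trost-type deallylation by zerovalent palladium, formate as hydride source), after which the enediol ketonises to the aryl ketone and C3 should settle under the amine buffer as the 2,3-trans isomer with both substituents equatorial, while C2, no longer acidic and with its 4'-oxygen benzylated, is not touched.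

Step 12
Reactants: 19 the hexa-O-benzyl compound
Product: 20 (2R,3R)-8-[5-(5,7-dihydroxy-4-oxo-4H-chromen-2-yl)-2-hydroxyphenyl]-3,5,7-trihydroxy-2-(4-hydroxyphenyl)chroman-4-one
Conditions: H2 (1 atm), palladium on carbon (10% Pd/C), THF/MeOH, rt
Reagents that add atoms: none
Why: Hydrogenolysis of six aryl benzyl ethers under neutral conditions, which should spare the flavone double bond, both aryl ketones and both stereocentres if hydrogen uptake is monitored.

## Compound list

1 | 1-[2,4-bis(benzyloxy)-6-hydroxyphenyl]ethan-1-one | CC(=O)c1c(O)cc(OCc2ccccc2)cc1OCc1ccccc1 | starting material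
2 | 4-(benzyloxy)-3-bromobenzaldehyde | O=Cc1ccc(OCc2ccccc2)c(Br)c1 | starting material
3 | (E)-1-[2,4-bis(benzyloxy)-6-hydroxyphenyl]-3-[4-(benzyloxy)-3-bromophenyl]prop-2-en-1-one | O=C(/C=C/c1ccc(OCc2ccccc2)c(Br)c1)c1c(O)cc(OCc2ccccc2)cc1OCc1ccccc1 | intermediate
4 | 5,7-bis(benzyloxy)-2-[4-(benzyloxy)-3-bromophenyl]-4H-chromen-4-one | O=c1cc(-c2ccc(OCc3ccccc3)c(Br)c2)oc2cc(OCc3ccccc3)cc(OCc3ccccc3)c12 | intermediate
5 | 5,7-bis(benzyloxy)-2-[4-(benzyloxy)-3-(4,4,5,5-tetramethyl-1,3,2-dioxaborolan-2-yl)phenyl]-4H-chromen-4-one | O=c1cc(-c2ccc(OCc3ccccc3)c(B3OC(C)(C)C(C)(C)O3)c2)oc2cc(OCc3ccccc3)cc(OCc3ccccc3)c12 | intermediate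
6 | 3,5-bis(benzyloxy)phenol | Oc1cc(OCc2ccccc2)cc(OCc2ccccc2)c1 | starting material
7 | 3,5-bis(benzyloxy)-2-(hydroxymethyl)phenol (not isolated) | OCc1c(O)cc(OCc2ccccc2)cc1OCc1ccccc1 | intermediate
8 | 2,4-bis(benzyloxy)-6-hydroxybenzaldehyde | O=Cc1c(O)cc(OCc2ccccc2)cc1OCc1ccccc1 | intermediate
9 | 4,6-bis(benzyloxy)-2-hydroxy-3-iodobenzaldehyde | O=Cc1c(O)c(I)c(OCc2ccccc2)cc1OCc1ccccc1 | intermediate
10 | 4,6-bis(benzyloxy)-3-{2-(benzyloxy)-5-[5,7-bis(benzyloxy)-4-oxo-4H-chromen-2-yl]phenyl}-2-hydroxybenzaldehyde | O=Cc1c(O)c(-c2cc(-c3cc(=O)c4c(OCc5ccccc5)cc(OCc5ccccc5)cc4o3)ccc2OCc2ccccc2)c(OCc2ccccc2)cc1OCc1ccccc1 | intermediate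
11 | 1-(benzyloxy)-4-(chloromethyl)benzene | ClCc1ccc(OCc2ccccc2)cc1 | starting material
12 | diallyl oxalate | C=CCOC(=O)C(=O)OCC=C | starting material
13 | [4-(benzyloxy)benzyl]magnesium chloride (not isolated) | Cl[Mg]Cc1ccc(OCc2ccccc2)cc1 | intermediate
14 | allyl 3-[4-(benzyloxy)phenyl]-2-oxopropanoate | C=CCOC(=O)C(=O)Cc1ccc(OCc2ccccc2)cc1 | intermediate
15 | allyl 3-[4-(benzyloxy)phenyl]-3-bromo-2-oxopropanoate (racemic) | C=CCOC(=O)C(=O)C(Br)c1ccc(OCc2ccccc2)cc1 | intermediate
16 | allyl 3-[4-(benzyloxy)phenyl]-3-(3,5-bis(benzyloxy)-6-{2-(benzyloxy)-5-[5,7-bis(benzyloxy)-4-oxo-4H-chromen-2-yl]phenyl}-2-formylphenoxy)-2-oxopropanoate (racemic, keto tautomer) | C=CCOC(=O)C(=O)C(Oc1c(C=O)c(OCc2ccccc2)cc(OCc2ccccc2)c1-c1cc(-c2cc(=O)c3c(OCc4ccccc4)cc(OCc4ccccc4)cc3o2)ccc1OCc1ccccc1)c1ccc(OCc2ccccc2)cc1 | intermediate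
17 | allyl (2R,3S)-5,7-bis(benzyloxy)-8-{2-(benzyloxy)-5-[5,7-bis(benzyloxy)-4-oxo-4H-chromen-2-yl]phenyl}-2-[4-(benzyloxy)phenyl]-3-hydroxy-4-oxochromane-3-carboxylate | O=C1c2c(OCc3ccccc3)cc(OCc3ccccc3)c(-c3cc(-c4cc(=O)c5c(OCc6ccccc6)cc(OCc6ccccc6)cc5o4)ccc3OCc3ccccc3)c2O[C@H](c2ccc(OCc3ccccc3)cc2)[C@@]1(O)C(=O)OCC=C | intermediate
18 | (2R,3S)-5,7-bis(benzyloxy)-8-{2-(benzyloxy)-5-[5,7-bis(benzyloxy)-4-oxo-4H-chromen-2-yl]phenyl}-2-[4-(benzyloxy)phenyl]-3-hydroxy-4-oxochromane-3-carboxylic acid (not isolated) | O=C1c2c(OCc3ccccc3)cc(OCc3ccccc3)c(-c3cc(-c4cc(=O)c5c(OCc6ccccc6)cc(OCc6ccccc6)cc5o4)ccc3OCc3ccccc3)c2O[C@H](c2ccc(OCc3ccccc3)cc2)[C@@]1(O)C(=O)O | intermediate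
19 | (2R,3R)-5,7-bis(benzyloxy)-8-{2-(benzyloxy)-5-[5,7-bis(benzyloxy)-4-oxo-4H-chromen-2-yl]phenyl}-2-[4-(benzyloxy)phenyl]-3-hydroxychroman-4-one | O=C1c2c(OCc3ccccc3)cc(OCc3ccccc3)c(-c3cc(-c4cc(=O)c5c(OCc6ccccc6)cc(OCc6ccccc6)cc5o4)ccc3OCc3ccccc3)c2O[C@H](c2ccc(OCc3ccccc3)cc2)[C@H]1O | intermediate
20 | (2R,3R)-8-[5-(5,7-dihydroxy-4-oxo-4H-chromen-2-yl)-2-hydroxyphenyl]-3,5,7-trihydroxy-2-(4-hydroxyphenyl)chroman-4-one | O=C1c2c(O)cc(O)c(-c3cc(-c4cc(=O)c5c(O)cc(O)cc5o4)ccc3O)c2O[C@H](c2ccc(O)cc2)[C@H]1O | target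

## Step count and risks

Total step count: 12. Longest linear sequence: 8 steps (steps 1, 2, 3, 6, 9, 10, 11, 12).

Steps most likely to fail:

1. Step 10 (proposed new method). The carbene may add too slowly to the di-ortho-substituted, electron-rich aldehyde, so that base-induced aldol addition of the C2 enolate to the aldehyde takes over. Ring closure may also fail to discriminate between the two C2 epimers, which would erode the configuration at C2. The fallback uses known chemistry; it sets out from 1 and 5 and comes back to the route at 19. Iodination of 1 (N-iodosuccinimide, DMF) should give 1-[4,6-bis(benzyloxy)-2-hydroxy-3-iodophenyl]ethan-1-one F1. Suzuki–Miyaura coupling of F1 with 5 (Pd(OAc)2, SPhos, K3PO4, toluene/H2O) should give the biaryl ketone F2. Protection of the phenol (MOMCl, NaH, DMF) should give the methoxymethyl ether F3. Claisen–Schmidt condensation with 4-(benzyloxy)benzaldehyde (KOH, EtOH/THF) should give the chalcone F4. Julia–Colonna epoxidation (poly-L-leucine, urea–hydrogen peroxide, DBU, THF) should give the (2R,3S)-epoxy ketone F5. HCl in MeOH/THF should then remove the methoxymethyl group, and the freed phenol should open the epoxide at the benzylic carbon in a 6-endo mode with inversion to give 19.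

2. Step 9. Solvolysis or enolisation of the labile benzylic bromide may outrun SN2 attack by the hindered, hydrogen-bonded phenoxide, and the carbonate may trigger aldol addition of the product enolate to the aldehyde. The fallback sets out from 14 (with 10) and comes back at 16. Diazo transfer to 14 (4-acetamidobenzenesulfonyl azide, DBU, MeCN; Regitz reaction) should give allyl 3-[4-(benzyloxy)phenyl]-3-diazo-2-oxopropanoate F6. Rh2(OAc)4-catalysed O–H insertion of the carbenoid from F6 into the phenol of 10 (CH2Cl2, rt) should form the same ether 16 under neutral conditions.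

3. Step 6. Protodeboronation of the poorly soluble flavone boronate and hydrodeiodination of the phenoxide may outcompete the hindered transmetalation. The fallback builds the flavone after the biaryl bond; it sets out from 2 (with 9 and 1) and comes back at 10. Miyaura borylation of 2 should give 4-(benzyloxy)-3-(4,4,5,5-tetramethyl-1,3,2-dioxaborolan-2-yl)benzaldehyde F7. Suzuki–Miyaura coupling of F7 (used in excess) with 9 should give the biaryl dialdehyde F8. Claisen–Schmidt condensation of 1 at the more electrophilic, non-chelated formyl group of F8 should give the chalcone F9. Iodine-catalysed oxidative cyclisation of F9 in DMSO should give 10.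

## Further compounds

F1 | step 10 | 1-[4,6-bis(benzyloxy)-2-hydroxy-3-iodophenyl]ethan-1-one | CC(=O)c1c(O)c(I)c(OCc2ccccc2)cc1OCc1ccccc1
F2 | step 10 | 1-[4,6-bis(benzyloxy)-3-{2-(benzyloxy)-5-[5,7-bis(benzyloxy)-4-oxo-4H-chromen-2-yl]phenyl}-2-hydroxyphenyl]ethan-1-one | CC(=O)c1c(O)c(-c2cc(-c3cc(=O)c4c(OCc5ccccc5)cc(OCc5ccccc5)cc4o3)ccc2OCc2ccccc2)c(OCc2ccccc2)cc1OCc1ccccc1
F3 | step 10 | 1-[4,6-bis(benzyloxy)-3-{2-(benzyloxy)-5-[5,7-bis(benzyloxy)-4-oxo-4H-chromen-2-yl]phenyl}-2-(methoxymethoxy)phenyl]ethan-1-one | CC(=O)c1c(OCOC)c(-c2cc(-c3cc(=O)c4c(OCc5ccccc5)cc(OCc5ccccc5)cc4o3)ccc2OCc2ccccc2)c(OCc2ccccc2)cc1OCc1ccccc1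
F4 | step 10 | (E)-1-[4,6-bis(benzyloxy)-3-{2-(benzyloxy)-5-[5,7-bis(benzyloxy)-4-oxo-4H-chromen-2-yl]phenyl}-2-(methoxymethoxy)phenyl]-3-[4-(benzyloxy)phenyl]prop-2-en-1-one | O=C(/C=C/c1ccc(OCc2ccccc2)cc1)c1c(OCOC)c(-c2cc(-c3cc(=O)c4c(OCc5ccccc5)cc(OCc5ccccc5)cc4o3)ccc2OCc2ccccc2)c(OCc2ccccc2)cc1OCc1ccccc1
F5 | step 10 | [4,6-bis(benzyloxy)-3-{2-(benzyloxy)-5-[5,7-bis(benzyloxy)-4-oxo-4H-chromen-2-yl]phenyl}-2-(methoxymethoxy)phenyl]{(2R,3S)-3-[4-(benzyloxy)phenyl]oxiran-2-yl}methanone | O=C([C@@H]1O[C@H]1c1ccc(OCc2ccccc2)cc1)c1c(OCOC)c(-c2cc(-c3cc(=O)c4c(OCc5ccccc5)cc(OCc5ccccc5)cc4o3)ccc2OCc2ccccc2)c(OCc2ccccc2)cc1OCc1ccccc1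
F6 | step 9 | allyl 3-[4-(benzyloxy)phenyl]-3-diazo-2-oxopropanoate | C=CCOC(=O)C(=O)C(=[N+]=[N-])c1ccc(OCc2ccccc2)cc1
F7 | step 6 | 4-(benzyloxy)-3-(4,4,5,5-tetramethyl-1,3,2-dioxaborolan-2-yl)benzaldehyde | O=Cc1ccc(OCc2ccccc2)c(B2OC(C)(C)C(C)(C)O2)c1
F8 | step 6 | 4,6-bis(benzyloxy)-3-[2-(benzyloxy)-5-formylphenyl]-2-hydroxybenzaldehyde | O=Cc1ccc(OCc2ccccc2)c(-c2c(O)c(C=O)c(OCc3ccccc3)cc2OCc2ccccc2)c1
F9 | step 6 | 4,6-bis(benzyloxy)-3-{2-(benzyloxy)-5-[(E)-3-(2,4-bis(benzyloxy)-6-hydroxyphenyl)-3-oxoprop-1-en-1-yl]phenyl}-2-hydroxybenzaldehyde | O=C(/C=C/c1ccc(OCc2ccccc2)c(-c2c(O)c(C=O)c(OCc3ccccc3)cc2OCc2ccccc2)c1)c1c(O)cc(OCc2ccccc2)cc1OCc1ccccc1
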